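**Retrosynthetic overview**
- The acid comes from its methyl ester. C1–C2 are added to a 1,2-dioxan-3-ol by Wittig olefination, and C3–O is closed by intramolecular peroxy-Michael addition, which sets C3.
- Ring order: the 1,2-dioxane first (C6–O, by a hydroperoxy acetal tethered at C3 that opens the 6,7-epoxide), then the oxolane (C7–O displaces a C10 mesylate), both in one flask.
- C11–C12 is made by copper-catalysed opening of a terminal epoxide with the C12–C24 Grignard reagent.
- Key step: the (17Z,19Z)-diene of the C12–C24 chain is cut out of thiophene (1) by two nickel-catalysed C–S to C–C couplings, so the ring geometry becomes both Z-olefins.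
- The C3–C11 bis-epoxide comes from Julia–Kocienski olefination and Shi epoxidation.

Assumption: positions are numbered C1–C24 along the acid chain (C1 = carboxyl carbon); compounds 6, 9, 12, 25 and the L-fructose-derived Shi ketone are bought.

**Route**

Step 1
Reactants: 1 thiophene; 2 1-bromo-5-chloropentane
Product: 5 (1Z,3Z)-9-chloro-1-(methylsulfanyl)nona-1,3-diene, via (5-chloropentyl)magnesium bromide 3 (not isolated), via bromomagnesium dienethiolate 4 (not isolated)
Conditions: 2, Mg, THF, 25 °C; then 1 (5 equiv), NiCl2(Ph2PCH2CH2CH2PPh2) (5 mol%), toluene, 70 °C; then MeI, 0 → 23 °C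
Reagents that add atoms: iodomethane, CI
Why: Proposed new method: zerovalent nickel (formed from the nickel dichloride complex and the Grignard reagent) inserts into one C–S bond of thiophene, and transmetalation and reductive elimination form the C–C bond with retention so that the ring geometry becomes the (Z,Z)-diene; the excess of thiophene out-competes the sluggish dienethiolate for the catalyst so the reaction stops after one C–S bond, and MeI then caps sulfur; the closest known reaction is the nickel-catalysed Grignard ring-opening of thiophene to (Z,Z)-1,4-disubstituted butadienes (Wenkert-type Kumada coupling).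

Step 2
Reactants: 5 (1Z,3Z)-9-chloro-1-(methylsulfanyl)nona-1,3-diene; 6 but-3-en-1-ylmagnesium bromide
Product: 7 (5Z,7Z)-13-chlorotrideca-1,5,7-triene
Conditions: 6 (1.5 equiv, 0.5 M in THF), NiCl2(Ph2PCH2CH2CH2PPh2) (3 mol%), Et2O, 0 → 23 °C
Reagents that add atoms: none
Why: Nickel-catalysed Kumada-type coupling of an alkenyl sulfide with an alkyl Grignard reagent replaces sulfur by carbon with retention, so both olefins stay Z, and the alkyl chloride and terminal olefin are not touched.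

Step 3
Reactants: 8 4-chloro-1,1-dimethoxybutane; 9 1-phenyl-1H-tetrazole-5-thiol
Product: 10 5-[(4,4-dimethoxybutyl)sulfanyl]-1-phenyl-1H-tetrazole
Conditions: K2CO3, NaI (10 mol%), DMF, 60 °C
Reagents that add atoms: none
Why: SN2 S-alkylation of the tetrazolethiolate, assisted by iodide exchange; no stereocentre is involved.

Step 4
Reactants: 10 5-[(4,4-dimethoxybutyl)sulfanyl]-1-phenyl-1H-tetrazole
Product: 11 5-[(4,4-dimethoxybutyl)sulfonyl]-1-phenyl-1H-tetrazole
Conditions: mCPBA (2.3 equiv), NaHCO3, CH2Cl2, 0 → 23 °C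
Reagents that add atoms: 3-chloroperbenzoic acid, OOC(=O)c1cccc(Cl)c1
Why: Peracid oxidation of the sulfide to the sulfone; the NaHCO3 buffer keeps the acetal intact.

Step 5
Reactants: 12 (2R)-2-(but-3-en-1-yl)oxirane
Product: 14 3-[(2R)-oxiran-2-yl]propanal, via ozonide 13 (not isolated)
Conditions: O3, CH2Cl2, −78 °C; then PPh3, −78 → 23 °C
Reagents that add atoms: ozone, [O-][O+]=O
Why: Ozonolysis with reductive work-up cleaves the terminal olefin to the aldehyde; the epoxide and its stereocentre (the future C10) are untouched.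

Step 6
Reactants: 11 5-[(4,4-dimethoxybutyl)sulfonyl]-1-phenyl-1H-tetrazole; 14 3-[(2R)-oxiran-2-yl]propanal
Product: 16 (2R)-2-[(3E)-7,7-dimethoxyhept-3-en-1-yl]oxirane, via potassium sulfonyl carbanion 15 (not isolated)
Conditions: 11, KN(SiMe3)2, DME, −60 °C; then 14, −60 → 23 °C
Reagents that add atoms: none
Why: Julia–Kocienski olefination (addition, Smiles rearrangement, loss of SO2) gives the (E)-olefin, expected at about 10:1 or better with the potassium counter-ion in DME; the epoxide stereocentre is not touched.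

Step 7
Reactants: 16 (2R)-2-[(3E)-7,7-dimethoxyhept-3-en-1-yl]oxirane
Product: 17 (2R)-2-{2-[(2S,3S)-3-(3,3-dimethoxypropyl)oxiran-2-yl]ethyl}oxirane
Conditions: L-fructose-derived Shi ketone (30 mol%), KHSO5 (as 2KHSO5·KHSO4·K2SO4), K2CO3, Bu4NHSO4, MeCN/CH2(OMe)2/aq. Na2B4O7 buffer (pH 10.5), 0 °C
Reagents that add atoms: potassium peroxymonosulfate, [K+].[O-]S(=O)(=O)OO
Why: Shi asymmetric epoxidation through the spiro transition state gives the (S,S)-trans-epoxide (C6 and C7) under reagent control with the enantiomeric ketone; the residual (Z)-olefin reacts much more slowly, and acetal and terminal epoxide survive the basic buffer.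

Step 8
Reactants: 7 (5Z,7Z)-13-chlorotrideca-1,5,7-triene; 17 (2R)-2-{2-[(2S,3S)-3-(3,3-dimethoxypropyl)oxiran-2-yl]ethyl}oxirane
Product: 20 (3S,10Z,12Z)-1-[(2S,3S)-3-(3,3-dimethoxypropyl)oxiran-2-yl]heptadeca-10,12,16-trien-3-yl methanesulfonate, via [(6Z,8Z)-trideca-6,8,12-trien-1-yl]magnesium chloride 18 (not isolated), via chloromagnesium alkoxide 19 (not isolated)
Conditions: 7, Mg, THF, 60 °C; then 17, CuI (10 mol%), THF, −40 °C; then MeSO2Cl, −40 → 0 °C
Reagents that add atoms: methanesulfonyl chloride, CS(=O)(=O)Cl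
Why: Copper-catalysed SN2 opening of the terminal epoxide at its CH2 group forms C11–C12 with retention at C10 (the trans-2,3-dialkyl epoxide and the acetal are inert at −40 °C), and the magnesium alkoxide is mesylated in the flask before it can attack the inner epoxide.

Step 9
Reactants: 20 (3S,10Z,12Z)-1-[(2S,3S)-3-(3,3-dimethoxypropyl)oxiran-2-yl]heptadeca-10,12,16-trien-3-yl methanesulfonate
Product: 23 (6R)-3-methoxy-6-{(2S,5R)-5-[(7Z,9Z)-tetradeca-7,9,13-trien-1-yl]oxolan-2-yl}-1,2-dioxane, via hydroperoxy acetal 21 (not isolated), via hydroxy mesylate 22 (not isolated)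
Conditions: anhydrous H2O2 in Et2O (6 equiv), 10-camphorsulfonic acid (10 mol%), 0 → 23 °C; aqueous wash; then pyridine, 40 °C
Reagents that add atoms: hydrogen peroxide, OO
Why: Proposed new method: acid-catalysed exchange of one acetal methoxy group by H2O2 gives hydroperoxy acetal 21, whose OOH group can only reach C6 and opens the trans-epoxide 6-exo-tet with inversion (C6 becomes R, the tether fixing the regiochemistry), and the C7 hydroxyl set free then displaces the C10 mesylate 5-exo-tet with inversion in warm pyridine (C10 becomes R, trans-oxolane); the closest known reactions are the H2O2/acid conversion of acetals into hydroperoxy acetals, the intramolecular opening of epoxides by hydroperoxides to 1,2-dioxanes, and the closure of hydroxy mesylates to oxolanes.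

Step 10
Reactants: 23 (6R)-3-methoxy-6-{(2S,5R)-5-[(7Z,9Z)-tetradeca-7,9,13-trien-1-yl]oxolan-2-yl}-1,2-dioxane
Product: 24 (6R)-6-{(2S,5R)-5-[(7Z,9Z)-tetradeca-7,9,13-trien-1-yl]oxolan-2-yl}-1,2-dioxan-3-ol
Conditions: H2SO4 (0.5 M aq.), THF, 23 °C
Reagents that add atoms: water, O
Why: Acid hydrolysis of the cyclic peroxy acetal to the peroxy hemiacetal; C3 is not yet a fixed stereocentre and the other three centres are untouched.

Step 11
Reactants: 24 (6R)-6-{(2S,5R)-5-[(7Z,9Z)-tetradeca-7,9,13-trien-1-yl]oxolan-2-yl}-1,2-dioxan-3-ol; 25 methyl (triphenylphosphoranylidene)acetate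
Product: 27 methyl 2-[(3R,6R)-6-{(2S,5R)-5-[(7Z,9Z)-tetradeca-7,9,13-trien-1-yl]oxolan-2-yl}-1,2-dioxan-3-yl]acetate, via hydroperoxy enoate 26 (not isolated)
Conditions: 25 (1.5 equiv), CH2Cl2, 23 °C; then Et3N, CF3CH2OH, 23 → 40 °C
Reagents that add atoms: none
Why: Wittig olefination of the open hydroperoxy aldehyde form gives the (E)-enoate 26, and reversible base-mediated intramolecular peroxy-Michael addition (6-exo-trig) closes the dioxane through a chair with both substituents equatorial, so C3 is set R, trans to C6, under substrate (thermodynamic) control; the expected ratio is roughly 5–9:1 and the minor cis ester is removed by chromatography.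

Step 12
Reactants: 27 methyl 2-[(3R,6R)-6-{(2S,5R)-5-[(7Z,9Z)-tetradeca-7,9,13-trien-1-yl]oxolan-2-yl}-1,2-dioxan-3-yl]acetate
Product: 29 2-[(3R,6R)-6-{(2S,5R)-5-[(7Z,9Z)-tetradeca-7,9,13-trien-1-yl]oxolan-2-yl}-1,2-dioxan-3-yl]acetic acid, via lithium carboxylate 28 (not isolated)
Conditions: LiOH, THF/H2O (3:1), 0 → 23 °C; then 1 M HCl to pH 3
Reagents that add atoms: lithium hydroxide, [Li+].[OH-]
Why: Saponification of the methyl ester; no stereocentre is touched and the dialkyl peroxide and the diene survive cold aqueous LiOH.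

**Compound list**

1 | thiophene | c1ccsc1 | starting material
2 | 1-bromo-5-chloropentane | ClCCCCCBr | starting material
3 | (5-chloropentyl)magnesium bromide | ClCCCCC[Mg]Br | intermediate
4 | bromomagnesium (1Z,3Z)-9-chloronona-1,3-diene-1-thiolate | ClCCCCC/C=C\C=C/S[Mg]Br | intermediate
5 | (1Z,3Z)-9-chloro-1-(methylsulfanyl)nona-1,3-diene | ClCCCCC/C=C\C=C/SC | intermediate
6 | but-3-en-1-ylmagnesium bromide | C=CCC[Mg]Br | starting material
7 | (5Z,7Z)-13-chlorotrideca-1,5,7-triene | ClCCCCC/C=C\C=C/CCC=C | intermediate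
8 | 4-chloro-1,1-dimethoxybutane | COC(OC)CCCCl | starting material
9 | 1-phenyl-1H-tetrazole-5-thiol | Sc1nnnn1-c1ccccc1 | starting material
10 | 5-[(4,4-dimethoxybutyl)sulfanyl]-1-phenyl-1H-tetrazole | COC(OC)CCCSc1nnnn1-c1ccccc1 | intermediate
11 | 5-[(4,4-dimethoxybutyl)sulfonyl]-1-phenyl-1H-tetrazole | COC(OC)CCCS(=O)(=O)c1nnnn1-c1ccccc1 | intermediate
12 | (2R)-2-(but-3-en-1-yl)oxirane | C=CCC[C@@H]1CO1 | starting material
13 | 3-{2-[(2R)-oxiran-2-yl]ethyl}-1,2,4-trioxolane (ozonide) | O1OC(CC[C@@H]2CO2)OC1 | intermediate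
14 | 3-[(2R)-oxiran-2-yl]propanal | O=CCC[C@@H]1CO1 | intermediate
15 | potassium 4,4-dimethoxy-1-[(1-phenyl-1H-tetrazol-5-yl)sulfonyl]butan-1-ide | COC(OC)CC[CH-]S(=O)(=O)c1nnnn1-c1ccccc1.[K+] | intermediate
16 | (2R)-2-[(3E)-7,7-dimethoxyhept-3-en-1-yl]oxirane | COC(OC)CC/C=C/CC[C@@H]1CO1 | intermediate
17 | (2R)-2-{2-[(2S,3S)-3-(3,3-dimethoxypropyl)oxiran-2-yl]ethyl}oxirane | COC(OC)CC[C@@H]1O[C@H]1CC[C@@H]2CO2 | intermediate
18 | [(6Z,8Z)-trideca-6,8,12-trien-1-yl]magnesium chloride | Cl[Mg]CCCCC/C=C\C=C/CCC=C | intermediate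
19 | chloromagnesium (3S,10Z,12Z)-1-[(2S,3S)-3-(3,3-dimethoxypropyl)oxiran-2-yl]heptadeca-10,12,16-trien-3-olate | COC(OC)CC[C@@H]1O[C@H]1CC[C@@H](O[Mg]Cl)CCCCCC/C=C\C=C/CCC=C | intermediate
20 | (3S,10Z,12Z)-1-[(2S,3S)-3-(3,3-dimethoxypropyl)oxiran-2-yl]heptadeca-10,12,16-trien-3-yl methanesulfonate | COC(OC)CC[C@@H]1O[C@H]1CC[C@@H](OS(C)(=O)=O)CCCCCC/C=C\C=C/CCC=C | intermediate
21 | (3S,10Z,12Z)-1-[(2S,3S)-3-(3-hydroperoxy-3-methoxypropyl)oxiran-2-yl]heptadeca-10,12,16-trien-3-yl methanesulfonate (acetal carbon: both epimers) | COC(OO)CC[C@@H]1O[C@H]1CC[C@@H](OS(C)(=O)=O)CCCCCC/C=C\C=C/CCC=C | intermediate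
22 | (1S,4S,11Z,13Z)-1-hydroxy-1-[(3R)-6-methoxy-1,2-dioxan-3-yl]octadeca-11,13,17-trien-4-yl methanesulfonate (acetal carbon: both epimers) | COC1CC[C@@H](OO1)[C@@H](O)CC[C@@H](OS(C)(=O)=O)CCCCCC/C=C\C=C/CCC=C | intermediate
23 | (6R)-3-methoxy-6-{(2S,5R)-5-[(7Z,9Z)-tetradeca-7,9,13-trien-1-yl]oxolan-2-yl}-1,2-dioxane (C3: both epimers) | C=CCC/C=C\C=C/CCCCCC[C@@H]1CC[C@@H]([C@H]2CCC(OC)OO2)O1 | intermediate
24 | (6R)-6-{(2S,5R)-5-[(7Z,9Z)-tetradeca-7,9,13-trien-1-yl]oxolan-2-yl}-1,2-dioxan-3-ol (C3: both epimers) | C=CCC/C=C\C=C/CCCCCC[C@@H]1CC[C@@H]([C@H]2CCC(O)OO2)O1 | intermediate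
25 | methyl (triphenylphosphoranylidene)acetate | COC(=O)C=P(c1ccccc1)(c1ccccc1)c1ccccc1 | starting material
26 | methyl (2E,6R)-6-hydroperoxy-6-{(2S,5R)-5-[(7Z,9Z)-tetradeca-7,9,13-trien-1-yl]oxolan-2-yl}hex-2-enoate | C=CCC/C=C\C=C/CCCCCC[C@@H]1CC[C@@H]([C@H](OO)CC/C=C/C(=O)OC)O1 | intermediate
27 | methyl 2-[(3R,6R)-6-{(2S,5R)-5-[(7Z,9Z)-tetradeca-7,9,13-trien-1-yl]oxolan-2-yl}-1,2-dioxan-3-yl]acetate | C=CCC/C=C\C=C/CCCCCC[C@@H]1CC[C@@H]([C@H]2CC[C@H](CC(=O)OC)OO2)O1 | intermediate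
28 | lithium 2-[(3R,6R)-6-{(2S,5R)-5-[(7Z,9Z)-tetradeca-7,9,13-trien-1-yl]oxolan-2-yl}-1,2-dioxan-3-yl]acetate | C=CCC/C=C\C=C/CCCCCC[C@@H]1CC[C@@H]([C@H]2CC[C@H](CC(=O)[O-])OO2)O1.[Li+] | intermediate
29 | 2-[(3R,6R)-6-{(2S,5R)-5-[(7Z,9Z)-tetradeca-7,9,13-trien-1-yl]oxolan-2-yl}-1,2-dioxan-3-yl]acetic acid | C=CCC/C=C\C=C/CCCCCC[C@@H]1CC[C@@H]([C@H]2CC[C@H](CC(=O)O)OO2)O1 | target

**Step count**
Total: 12 steps. Longest linear sequence: 9 steps (3, 4, 6, 7, 8, 9, 10, 11, 12).

**Steps most likely to fail, with fallbacks**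

Step 1. The ring-opening may not stop after one C–S bond, β-hydride elimination may give reduced diene, and thiolate 4 may alkylate its own chloride. The fallback builds the chain from alkynes instead. It sets out from 2, which is treated with lithium acetylide–ethylenediamine in DMSO to give 7-chlorohept-1-yne F1. Commercial hex-5-en-1-yne is brominated (NBS, AgNO3 cat.) to 6-bromohex-1-en-5-yne F2. Cadiot–Chodkiewicz coupling of F1 with F2 (CuCl, NH2OH·HCl, EtNH2) gives 13-chlorotridec-1-ene-5,7-diyne F3. Zinc activated with Cu(OAc)2 and AgNO3 in MeOH/H2O reduces both triple bonds cis, and the route is rejoined at 7.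

Step 9. The acetal oxygen may open the epoxide itself (giving a peroxide-free oxolane), or the C7 hydroxyl may add to C3. The fallback drops the tether and closes the dioxane by conjugate addition. It sets out from 20, whose acetal is cleaved with pyridinium tosylate in wet acetone to 3-[(2S,3S)-3-{(3S,10Z,12Z)-3-[(methanesulfonyl)oxy]heptadeca-10,12,16-trien-1-yl}oxiran-2-yl]propanal F4. Wittig reaction with 25 gives methyl (2E)-5-[(2S,3S)-3-{(3S,10Z,12Z)-3-[(methanesulfonyl)oxy]heptadeca-10,12,16-trien-1-yl}oxiran-2-yl]pent-2-enoate F5. Perhydrolysis of the epoxide with ethereal H2O2 and catalytic H3PMo12O40 gives methyl (2E,6R,7S,10S,17Z,19Z)-6-hydroperoxy-7-hydroxy-10-[(methanesulfonyl)oxy]tetracosa-2,17,19,23-tetraenoate F6 together with its C7-hydroperoxy regioisomer, which is separated (about half the material is lost). Et3N in CF3CH2OH (peroxy-Michael) and then warm pyridine (oxolane closure) bring F6 back to the route at 27.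

Step 11. The ylide may reduce the hydroperoxide, and the trans/cis ratio at C3 may be modest if the Michael addition does not equilibrate. The fallback works at the aldehyde level, where the conjugate addition is fast and reversible through an iminium ion. It sets out from 24, which reacts with (triphenylphosphoranylidene)acetaldehyde to give (2E,6R)-6-hydroperoxy-6-{(2S,5R)-5-[(7Z,9Z)-tetradeca-7,9,13-trien-1-yl]oxolan-2-yl}hex-2-enal F7. Pyrrolidine/AcOH (20 mol%) closes it to the equilibrated trans aldehyde 2-[(3R,6R)-6-{(2S,5R)-5-[(7Z,9Z)-tetradeca-7,9,13-trien-1-yl]oxolan-2-yl}-1,2-dioxan-3-yl]acetaldehyde F8. Oxidation with NaClO2, NaH2PO4 and 2-methylbut-2-ene rejoins the route at 29.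

Further compounds
F1 | step 1 | 7-chlorohept-1-yne | ClCCCCCC#C
F2 | step 1 | 6-bromohex-1-en-5-yne | BrC#CCCC=C
F3 | step 1 | 13-chlorotridec-1-ene-5,7-diyne | ClCCCCCC#CC#CCCC=C
F4 | step 9 | 3-[(2S,3S)-3-{(3S,10Z,12Z)-3-[(methanesulfonyl)oxy]heptadeca-10,12,16-trien-1-yl}oxiran-2-yl]propanal | O=CCC[C@@H]1O[C@H]1CC[C@@H](OS(C)(=O)=O)CCCCCC/C=C\C=C/CCC=C
F5 | step 9 | methyl (2E)-5-[(2S,3S)-3-{(3S,10Z,12Z)-3-[(methanesulfonyl)oxy]heptadeca-10,12,16-trien-1-yl}oxiran-2-yl]pent-2-enoate | COC(=O)/C=C/CC[C@@H]1O[C@H]1CC[C@@H](OS(C)(=O)=O)CCCCCC/C=C\C=C/CCC=C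
F6 | step 9 | methyl (2E,6R,7S,10S,17Z,19Z)-6-hydroperoxy-7-hydroxy-10-[(methanesulfonyl)oxy]tetracosa-2,17,19,23-tetraenoate | COC(=O)/C=C/CC[C@@H](OO)[C@@H](O)CC[C@@H](OS(C)(=O)=O)CCCCCC/C=C\C=C/CCC=C
F7 | step 11 | (2E,6R)-6-hydroperoxy-6-{(2S,5R)-5-[(7Z,9Z)-tetradeca-7,9,13-trien-1-yl]oxolan-2-yl}hex-2-enal | C=CCC/C=C\C=C/CCCCCC[C@@H]1CC[C@@H]([C@H](OO)CC/C=C/C=O)O1
F8 | step 11 | 2-[(3R,6R)-6-{(2S,5R)-5-[(7Z,9Z)-tetradeca-7,9,13-trien-1-yl]oxolan-2-yl}-1,2-dioxan-3-yl]acetaldehyde | C=CCC/C=C\C=C/CCCCCC[C@@H]1CC[C@@H]([C@H]2CC[C@H](CC=O)OO2)O1
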